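**Plan**

- Rings: A is the 3-hydroxyphenyl ring, B the para-phenylene ring on the ether oxygen, C the ring that carries that oxygen next to a free OH, D the hydroquinone ring. The four phenols are traced back to methyl ethers.
- The CH2–CH2 bridge between ring A and ring B consists of two unsubstituted carbons, each bonded to one aryl carbon. It is taken back to C≡C and cut at both aryl–C(sp) bonds into 3-iodoanisole, propiolic acid (a C2 unit with a terminal C–H end and a CO2H end) and the 4-bromophenyl ether of the ring C/ring D bibenzyl.
- That bromide is cut at the O–C(ring B) bond (Chan–Lam coupling with 4-bromophenylboronic acid). The ring C/ring D bridge is cut at the C=C level (Wittig reaction of O-benzylisovanillin with a 2,5-dimethoxybenzyl ylide).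
- Forward: ylide salt, Wittig reaction joining ring D to ring C, hydrogenation that also frees the ring C phenol, attachment of ring B through oxygen, attachment of ring A with its C2 bridge in one flask, hydrogenation, demethylation. All four benzene rings are bought; none is built.
- Stereochemistry: the target has no stereocentre and no double bond; the stilbene geometry from the Wittig step is erased by hydrogenation.

Key step: step 5

Assumption: (2,5-dimethoxyphenyl)methanol and 3-(benzyloxy)-4-methoxybenzaldehyde (the benzyl ether of isovanillin) are taken as catalogue chemicals.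

**Route**

Step 1
Reactants: 1 (2,5-dimethoxyphenyl)methanol
Product: 2 (2,5-dimethoxybenzyl)triphenylphosphonium bromide
Conditions: PPh3·HBr (1.05 equiv), MeCN, reflux
Reagents that add atoms: triphenylphosphine hydrobromide, [Br-].c1ccc([PH+](c2ccccc2)c2ccccc2)cc1
Why: Phosphonium salt formation from a benzylic alcohol with triphenylphosphine hydrobromide; the ortho-methoxy group eases ionisation of the protonated alcohol and PPh3 captures the benzylic carbon, so no benzyl halide has to be isolated.

Step 2
Reactants: 2 (2,5-dimethoxybenzyl)triphenylphosphonium bromide; 3 3-(benzyloxy)-4-methoxybenzaldehyde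
Product: 5 2-[2-(3-(benzyloxy)-4-methoxyphenyl)ethenyl]-1,4-dimethoxybenzene (E/Z mixture), via (2,5-dimethoxybenzylidene)triphenylphosphorane 4 (not isolated)
Conditions: KOtBu (1.1 equiv), THF, 0 °C; then 3, 0 °C to 25 °C
Reagents that add atoms: none
Why: Wittig olefination of a non-enolisable aryl aldehyde with a semi-stabilised benzylic ylide is reliable, and the mixture of alkene isomers is of no consequence because the double bond is saturated in the next step.

Step 3
Reactants: 5 2-[2-(3-(benzyloxy)-4-methoxyphenyl)ethenyl]-1,4-dimethoxybenzene (E/Z mixture)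
Product: 6 5-[2-(2,5-dimethoxyphenyl)ethyl]-2-methoxyphenol
Conditions: H2 (1 atm), 10% Pd/C, EtOAc/MeOH, 25 °C
Reagents that add atoms: none
Why: Catalytic hydrogenation over Pd/C should saturate the stilbene and hydrogenolyse the benzyl ether in one operation, while the aryl methyl ethers are inert.

Step 4
Reactants: 6 5-[2-(2,5-dimethoxyphenyl)ethyl]-2-methoxyphenol; 7 4-bromophenylboronic acid
Product: 8 2-[2-(3-(4-bromophenoxy)-4-methoxyphenyl)ethyl]-1,4-dimethoxybenzene
Conditions: Cu(OAc)2 (1 equiv), pyridine (5 equiv), 4 Å molecular sieves, CH2Cl2, air, 25 °C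
Reagents that add atoms: none
Why: Chan–Lam oxidative C–O coupling (aryl transfer from boron to the divalent copper phenoxide, then reductive elimination from trivalent copper) runs at room temperature, where the C–Br bond needed for step 5 is untouched.

Step 5
Reactants: 9 3-iodoanisole; 10 propiolic acid; 8 2-[2-(3-(4-bromophenoxy)-4-methoxyphenyl)ethyl]-1,4-dimethoxybenzene
Product: 12 2-[2-(4-methoxy-3-{4-[(3-methoxyphenyl)ethynyl]phenoxy}phenyl)ethyl]-1,4-dimethoxybenzene, via 3-(3-methoxyphenyl)propiolic acid 11 (not isolated)
Conditions: 9, 10, PdCl2(PPh3)2 (5 mol%), dppb (10 mol%), DBU (2.5 equiv), DMSO, 25 °C; then 8, 100 °C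
Reagents that add atoms: none
Why: Zerovalent palladium, formed in the flask from PdCl2(PPh3)2 and held by dppb, inserts at 25 °C only into the C–I bond of 9, and the DBU salt of 10 is coupled through its terminal C–H (copper-free Sonogashira reaction) to give propiolate 11, whose carboxylate is not yet extruded at this temperature. After 8 is added and the mixture heated, oxidative addition into the C–Br bond, exchange of bromide for the propiolate on divalent palladium, loss of CO2 to an aryl(alkynyl)palladium species and reductive elimination should form the second aryl–C(sp) bond. The closest known reaction type is the one-pot Sonogashira/decarboxylative alkynylation that joins an aryl iodide, propiolic acid and an aryl bromide to an unsymmetrical diarylalkyne. No ring is closed and no stereocentre is created. The selectivity needed is the order of the two arylations; it is secured by the iodide/bromide reactivity gap, by adding 8 only once 9 is consumed and by the higher temperature that decarboxylation requires, and any 11 that loses CO2 prematurely to the terminal alkyne can still reach 12 by Sonogashira coupling with 8. The methyl ethers, the diaryl ether and the saturated bridge of 8 are spectators, and the electron-rich para-aryloxy bromide is the slower partner, which is why it is given the heated stage and the bidentate phosphine.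

Step 6
Reactants: 12 2-[2-(4-methoxy-3-{4-[(3-methoxyphenyl)ethynyl]phenoxy}phenyl)ethyl]-1,4-dimethoxybenzene
Product: 13 2-[2-(4-methoxy-3-{4-[2-(3-methoxyphenyl)ethyl]phenoxy}phenyl)ethyl]-1,4-dimethoxybenzene
Conditions: H2 (1–3 atm), 10% Pd/C, EtOAc/EtOH, 25 °C
Reagents that add atoms: none
Why: Catalytic hydrogenation of a diarylalkyne over Pd/C should go through to the bibenzyl, while the diaryl ether and the methyl ethers do not react under these mild conditions.

Step 7
Reactants: 13 2-[2-(4-methoxy-3-{4-[2-(3-methoxyphenyl)ethyl]phenoxy}phenyl)ethyl]-1,4-dimethoxybenzene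
Product: 14 2-[2-(4-hydroxy-3-{4-[2-(3-hydroxyphenyl)ethyl]phenoxy}phenyl)ethyl]benzene-1,4-diol (CNP0300581.0)
Conditions: BBr3 (8 equiv), CH2Cl2, −78 °C to 25 °C; then H2O, 0 °C, work-up under argon
Reagents that add atoms: none
Why: BBr3 ether cleavage (Lewis acid complexation at oxygen, then bromide attack at the methyl carbon) should remove all four methyl ethers, whereas the diaryl ether offers no sp3 carbon for attack and stays intact.

**Compound list**

1 | (2,5-dimethoxyphenyl)methanol | COc1ccc(OC)c(CO)c1 | starting material
2 | (2,5-dimethoxybenzyl)triphenylphosphonium bromide | COc1ccc(OC)c(C[P+](c2ccccc2)(c2ccccc2)c2ccccc2)c1.[Br-] | intermediate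
3 | 3-(benzyloxy)-4-methoxybenzaldehyde | COc1ccc(C=O)cc1OCc1ccccc1 | starting material
4 | (2,5-dimethoxybenzylidene)triphenylphosphorane (ylide formed in the flask, not isolated) | COc1ccc(OC)c(C=P(c2ccccc2)(c2ccccc2)c2ccccc2)c1 | intermediate
5 | 2-[2-(3-(benzyloxy)-4-methoxyphenyl)ethenyl]-1,4-dimethoxybenzene (E/Z mixture, geometry not controlled) | COc1ccc(OC)c(C=Cc2ccc(OC)c(OCc3ccccc3)c2)c1 | intermediate
6 | 5-[2-(2,5-dimethoxyphenyl)ethyl]-2-methoxyphenol | COc1ccc(OC)c(CCc2ccc(OC)c(O)c2)c1 | intermediate
7 | 4-bromophenylboronic acid | OB(O)c1ccc(Br)cc1 | starting material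
8 | 2-[2-(3-(4-bromophenoxy)-4-methoxyphenyl)ethyl]-1,4-dimethoxybenzene | COc1ccc(OC)c(CCc2ccc(OC)c(Oc3ccc(Br)cc3)c2)c1 | intermediate
9 | 3-iodoanisole | COc1cccc(I)c1 | starting material
10 | propiolic acid | C#CC(=O)O | starting material
11 | 3-(3-methoxyphenyl)propiolic acid (present as its DBU salt, not isolated) | COc1cccc(C#CC(=O)O)c1 | intermediate
12 | 2-[2-(4-methoxy-3-{4-[(3-methoxyphenyl)ethynyl]phenoxy}phenyl)ethyl]-1,4-dimethoxybenzene | COc1cccc(C#Cc2ccc(Oc3cc(CCc4cc(OC)ccc4OC)ccc3OC)cc2)c1 | intermediate
13 | 2-[2-(4-methoxy-3-{4-[2-(3-methoxyphenyl)ethyl]phenoxy}phenyl)ethyl]-1,4-dimethoxybenzene | COc1cccc(CCc2ccc(Oc3cc(CCc4cc(OC)ccc4OC)ccc3OC)cc2)c1 | intermediate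
14 | 2-[2-(4-hydroxy-3-{4-[2-(3-hydroxyphenyl)ethyl]phenoxy}phenyl)ethyl]benzene-1,4-diol | Oc1cccc(CCc2ccc(Oc3cc(CCc4cc(O)ccc4O)ccc3O)cc2)c1 | target

**Step count**

Total steps: 7. Longest linear sequence: 7 steps (1 → 2 → 5 → 6 → 8 → 12 → 13 → 14).

**Steps most likely to fail**

Step 5. The risk is slow oxidative addition of the electron-rich para-aryloxy bromide in the heated stage, so that decarboxylation outruns cross-coupling and the propiolate is lost to protodecarboxylation and alkyne homocoupling. The fallback sets out from 8 and replaces the propiolate linchpin by a stepwise acetylene relay. Sonogashira coupling of 8 with ethynyltrimethylsilane (PdCl2(PPh3)2, CuI, Et3N, 80 °C) should give the 4-[(trimethylsilyl)ethynyl]phenyl ether of phenol 6 F1. Methanolysis (K2CO3, MeOH, 25 °C) should give the 4-ethynylphenyl ether of phenol 6 F2. A room-temperature Sonogashira coupling of this terminal alkyne with 3-iodoanisole 9 (PdCl2(PPh3)2, CuI, Et3N) comes back to the route at 12.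

Step 4. The risk is a stalled copper-mediated C–O coupling at the phenol flanked by an ortho-methoxy group, while protodeboronation and oxidative homocoupling use up the boronic acid. The fallback sets out from 6 and builds the ether by nucleophilic aromatic substitution instead. 1-Fluoro-4-nitrobenzene, K2CO3, DMF, 80 °C should give the 4-nitrophenyl ether of phenol 6 F3. Hydrogenation over Pd/C should give the 4-aminophenyl ether of phenol 6 F4. Diazotisation (NaNO2, aqueous HBr/MeCN, 0 °C) followed by Sandmeyer bromination with CuBr comes back to the route at 8.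

Step 7. The risk is incomplete cleavage of one of the four methyl ethers together with air oxidation of the ring D hydroquinone to the quinone during aqueous work-up and chromatography. The fallback sets out from 13 and isolates the product through a stable derivative. Demethylation in molten pyridinium chloride (190 °C, argon) and direct acetylation of the crude polyphenol (Ac2O, pyridine) should give the tetraacetate of 14 F5, which is stable to air and silica and can be separated from partly methylated material. Acid-catalysed methanolysis (HCl in degassed MeOH, 25 °C) then comes back to the route at 14 with only volatile by-products.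

**Further compounds**

F1 | step 5 | 4-[(trimethylsilyl)ethynyl]phenyl ether of phenol 6 | COc1ccc(OC)c(CCc2ccc(OC)c(Oc3ccc(C#C[Si](C)(C)C)cc3)c2)c1
F2 | step 5 | 4-ethynylphenyl ether of phenol 6 | COc1ccc(OC)c(CCc2ccc(OC)c(Oc3ccc(C#C)cc3)c2)c1
F3 | step 4 | 4-nitrophenyl ether of phenol 6 | COc1ccc(OC)c(CCc2ccc(OC)c(Oc3ccc([N+](=O)[O-])cc3)c2)c1
F4 | step 4 | 4-aminophenyl ether of phenol 6 | COc1ccc(OC)c(CCc2ccc(OC)c(Oc3ccc(N)cc3)c2)c1
F5 | step 7 | tetraacetate of 14 | CC(=O)Oc1cccc(CCc2ccc(Oc3cc(CCc4cc(OC(C)=O)ccc4OC(C)=O)ccc3OC(C)=O)cc2)c1
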